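## Retrosynthetic overview

1. The target is methyl 2-[(3S,6S)-6-hexadecyl-6-methoxy-3,6-dihydro-1,2-dioxin-3-yl]acetate, with OMe and CH2CO2Me cis. C6 is a peroxyketal centre set last by acid equilibration in MeOH, so only C3 needs absolute control.
2. The dioxine ring is the only ring and is closed last. Disconnection of O2–C3 gives a catalyst-controlled 6-exo peroxy-Michael addition of a C6 methoxy hydroperoxide onto the C2=C3 enoate, which requires the 4Z alkene.
3. The methoxy hydroperoxide comes from methyl (2E,4Z)-6-oxodocosa-2,4-dienoate with H2O2 and MeOH.
4. Key C2–C3 disconnection: the ester α-carbon acts as an electrophile (Rh carbenoid from methyl diazoacetate, an enolonium equivalent) toward the free α-carbon of 2-hexadecylfuran, a donor that becomes the ester β-carbon. Furan unravelling delivers the ketone, the 4Z alkene and the 2E enoate in one step.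
5. 2-Hexadecylfuran comes from 2-furyllithium (a masked acyl anion for C6) and 1-bromohexadecane; methyl diazoacetate comes from glycine methyl ester hydrochloride.

Assumption: the quinidine-derived catalyst of step 5 is taken to give the 3S series; if a first run shows 3R, its quinine-derived pseudoenantiomer is used instead.

## Route

Step 1
Reactants: 1 furan; 2 1-bromohexadecane
Product: 4 2-hexadecylfuran, via 2-furyllithium 3 (not isolated)
Conditions: n-BuLi (1.05 equiv), THF, −78 → 0 °C, 1 h; then 2 (0.9 equiv), 0 °C → rt, 16 h
Reagents that add atoms: none
Why: Oxygen-directed α-lithiation of furan followed by SN2 alkylation with the primary bromide (heteroaryl lithiation/alkylation), the furyl anion serving as the masked acyl anion of the future C6 ketone; no stereocentre is formed.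

Step 2
Reactants: 5 glycine methyl ester hydrochloride
Product: 6 methyl diazoacetate
Conditions: NaNO2 (1.2 equiv), H2SO4 (5 mol%), CH2Cl2/H2O, −5 °C; dried CH2Cl2 solution used directly, never concentrated
Reagents that add atoms: sodium nitrite, [Na+].[O-]N=O
Why: Diazotisation of a primary α-amino ester, in which the diazonium ion loses its acidified α-proton to give the stabilised diazo ester; no stereocentre is formed.

Step 3 (key step)
Reactants: 4 2-hexadecylfuran; 6 methyl diazoacetate
Product: 8 methyl (2E,4Z)-6-oxodocosa-2,4-dienoate, via cyclopropane adduct 7 (not isolated)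
Conditions: Rh2(OAc)4 (1 mol%), 4 (2 equiv, excess recovered), CH2Cl2, rt, 6 added over 6 h by syringe pump, dark; then 35 °C, 1 h; rapid chromatography on neutral silica, used at once
Reagents that add atoms: none
Why: Rhodium-carbenoid furan ring-opening (cyclopropanation then unravelling, the furan–diazo ester reaction of Wenkert type): the electrophilic carbenoid, an ester α-cation (enolonium) equivalent, is attacked by the free α-carbon of the 2-alkylfuran, which becomes the ester β-carbon, and collapse of adduct 7 with cleavage of the ring C–O bond releases the ketone, so the 4Z alkene is inherited from the furan ring and the new alkene is 2E; no stereocentre is formed.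

Step 4
Reactants: 8 methyl (2E,4Z)-6-oxodocosa-2,4-dienoate
Product: 9 methyl (2E,4Z)-6-hydroperoxy-6-methoxydocosa-2,4-dienoate (racemic at C6)
Conditions: urea–hydrogen peroxide (3 equiv), Sc(OTf)3 (5 mol%), MeOH, 0 °C, 2–4 h, dark; NaHCO3 quench
Reagents that add atoms: hydrogen peroxide (delivered as urea–hydrogen peroxide), OO; methanol, CO
Why: Acid-catalysed perketalisation of a ketone (oxocarbenium formation in methanol and capture by hydrogen peroxide, the stronger α-effect nucleophile, as used to make methoxy hydroperoxides for 1,2-dioxane synthesis); C6 is formed racemic, which does not matter because it is equilibrated in step 5, and the cold, dark, weakly Lewis-acidic conditions are chosen to keep the 4Z alkene and avoid uncatalysed ring closure.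

Step 5
Reactants: 9 methyl (2E,4Z)-6-hydroperoxy-6-methoxydocosa-2,4-dienoate
Product: 11 methyl 2-[(3S,6S)-6-hexadecyl-6-methoxy-3,6-dihydro-1,2-dioxin-3-yl]acetate (6-epi-chondrillin), via (3S,6R)-epimer 10 (not isolated)
Conditions: (a) 3-[[3,5-bis(trifluoromethyl)phenyl]amino]-4-[[(9R)-6'-methoxycinchonan-9-yl]amino]cyclobut-3-ene-1,2-dione (10 mol%), toluene, −20 °C, 24–48 h; (b) MeOH, (1S)-(+)-10-camphorsulfonic acid (0.3 equiv), 0 °C → rt, 3 h; chromatography
Reagents that add atoms: methanol, CO (stage b exchanges the C6 methoxy group)
Why: Proposed new method: an enantioselective 6-exo-trig intramolecular peroxy-Michael addition in which the quinuclidine base of the bifunctional catalyst ion-pairs the hydroperoxide (pKa about 12, comparable to a phenol) while the squaramide hydrogen-bonds the enoate, so that the O–C3 bond forms on one enoate face (3S) for both C6 epimers of 9 because 1,4-induction from C6 is weak, the closest known reactions being the diethylamine-mediated racemic peroxy-Michael closure of methoxy hydroperoxides onto enoates and base-catalysed enantioselective intramolecular oxa-Michael additions of phenols and alcohols to α,β-unsaturated esters; stage b then equilibrates only the ketal centre C6 through the cyclic allylic peroxycarbenium ion (acid-catalysed transketalisation in methanol) toward 11, which is expected to be favoured because its methoxy group is pseudoaxial (anomeric effect) and both carbon substituents are pseudoequatorial, while C3 is untouched.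

## Compound list

1 | furan | `c1ccoc1` | starting material
2 | 1-bromohexadecane | `CCCCCCCCCCCCCCCCBr` | starting material
3 | 2-furyllithium | `[Li]c1ccco1` | intermediate (not isolated)
4 | 2-hexadecylfuran | `CCCCCCCCCCCCCCCCc1ccco1` | intermediate
5 | glycine methyl ester hydrochloride | `COC(=O)C[NH3+].[Cl-]` | starting material
6 | methyl diazoacetate | `COC(=O)C=[N+]=[N-]` | intermediate
7 | methyl 3-hexadecyl-2-oxabicyclo[3.1.0]hex-3-ene-6-carboxylate (racemic, exo ester, one enantiomer drawn) | `CCCCCCCCCCCCCCCCC1=C[C@H]2[C@@H](O1)[C@@H]2C(=O)OC` | intermediate (not isolated)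
8 | methyl (2E,4Z)-6-oxodocosa-2,4-dienoate | `CCCCCCCCCCCCCCCCC(=O)/C=C\C=C\C(=O)OC` | intermediate
9 | methyl (2E,4Z)-6-hydroperoxy-6-methoxydocosa-2,4-dienoate (racemic at C6) | `CCCCCCCCCCCCCCCCC(OC)(OO)/C=C\C=C\C(=O)OC` | intermediate
10 | methyl 2-[(3S,6R)-6-hexadecyl-6-methoxy-3,6-dihydro-1,2-dioxin-3-yl]acetate (C6 epimer of the target) | `CCCCCCCCCCCCCCCC[C@]1(OC)C=C[C@H](CC(=O)OC)OO1` | intermediate (not isolated)
11 | methyl 2-[(3S,6S)-6-hexadecyl-6-methoxy-3,6-dihydro-1,2-dioxin-3-yl]acetate (6-epi-chondrillin) | `CCCCCCCCCCCCCCCC[C@@]1(OC)C=C[C@H](CC(=O)OC)OO1` | target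

## Step count

Total steps: 5. Longest linear sequence: 4 steps (1 → 3 → 4 → 5, from furan).

## Three steps most likely to fail

**Step 5 (highest risk).** The enantioselectivity of the peroxy-Michael closure is unproven. Racemic 9 makes the reaction doubly stereodifferentiating. The amine catalyst could also start a Kornblum–DeLaMare fragmentation of the product, so the reaction is kept at −20 °C and stopped at full conversion.

Fallback (resolution instead of asymmetric catalysis), setting out from 9 and coming back at 11: close the ring without stereocontrol using Et2NH (1.5 equiv) in CF3CH2OH at rt, the established conditions for this type of peroxy-Michael closure. Then equilibrate C6 with camphorsulfonic acid in MeOH as in stage b and isolate racemic methyl 2-[(3S*,6S*)-6-hexadecyl-6-methoxy-3,6-dihydro-1,2-dioxin-3-yl]acetate F1. Separate it by preparative chromatography on an amylose tris(3,5-dimethylphenylcarbamate) stationary phase into 11 and methyl 2-[(3R,6R)-6-hexadecyl-6-methoxy-3,6-dihydro-1,2-dioxin-3-yl]acetate F2, which is discarded.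

**Step 4.** The conjugated ketone may perketalise slowly, the 4Z alkene may isomerise under the Lewis acid, or 9 may ring-close racemically in the pot. In the last case the material is carried through the step 5 fallback.

Fallback (water-free two-stage ketal exchange instead of direct perhydration), setting out from 8 and coming back at 9: treat 8 with trimethyl orthoformate, MeOH and pyridinium p-toluenesulfonate (5 mol%) at 0 °C to give methyl (2E,4Z)-6,6-dimethoxydocosa-2,4-dienoate F3. Then exchange one methoxy group for OOH with anhydrous ethereal H2O2 (5 equiv) and pyridinium p-toluenesulfonate (5 mol%) at −20 °C (acid-catalysed perhydrolysis of a ketal) to reach 9.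

**Step 3.** Possible problems are carbenoid dimerisation, attack at the substituted double bond of the furan, a cyclopropane 7 that resists opening, or loss of the 4Z geometry on work-up.

## Further compounds

F1 | step 5 | racemic methyl 2-[(3S*,6S*)-6-hexadecyl-6-methoxy-3,6-dihydro-1,2-dioxin-3-yl]acetate (1:1 mixture of 11 and F2) | `CCCCCCCCCCCCCCCC[C@@]1(OC)C=C[C@H](CC(=O)OC)OO1.CCCCCCCCCCCCCCCC[C@]1(OC)C=C[C@@H](CC(=O)OC)OO1`
F2 | step 5 | methyl 2-[(3R,6R)-6-hexadecyl-6-methoxy-3,6-dihydro-1,2-dioxin-3-yl]acetate | `CCCCCCCCCCCCCCCC[C@]1(OC)C=C[C@@H](CC(=O)OC)OO1`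
F3 | step 4 | methyl (2E,4Z)-6,6-dimethoxydocosa-2,4-dienoate | `CCCCCCCCCCCCCCCCC(OC)(OC)/C=C\C=C\C(=O)OC`
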